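**Retrosynthetic overview**
1. Target 6 comes from O-acetylation of the erythro alcohol 5.
2. Alcohol 5 comes from chelation-controlled hydride reduction of the (S)-α-aryloxy ketone 4, so C7 is set from C8.
3. Ketone 4 comes from a catalytic asymmetric phase-transfer C-methylation of the achiral α-aryloxy ketone 3, an organocatalytic chiral ammonium ion-pair step that forms the C8–C9 bond and the first stereocentre (C8).
4. Ketone 3 comes from Williamson etherification of the achiral bromoketone 1 with the achiral phenol 2 (C8–O bond).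
5. No ring is formed: ring A (3,4-dimethoxyphenyl) and ring B (4-allyl-2,6-dimethoxyphenoxy) are bought intact.

Assumption: neolignan numbering is used (C7 benzylic, C8 ether carbon, C9 methyl). The target SMILES corresponds to the (7R,8S)-erythro isomer, which is (1R,2S) in propane numbering.

**Step 1**
Reactants: 1 2-bromo-1-(3,4-dimethoxyphenyl)ethan-1-one; 2 4-allyl-2,6-dimethoxyphenol
Product: 3 2-(4-allyl-2,6-dimethoxyphenoxy)-1-(3,4-dimethoxyphenyl)ethan-1-one
Conditions: K2CO3 (2 equiv), acetone, reflux, 6 h
Reagents that add atoms: none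
Why: Williamson ether synthesis, in which the carbonate-deprotonated phenol displaces the strongly SN2-activated α-keto bromide; the allyl group and aryl methyl ethers are inert, and 3 is achiral.

**Step 2**
Reactants: 3 2-(4-allyl-2,6-dimethoxyphenoxy)-1-(3,4-dimethoxyphenyl)ethan-1-one
Product: 4 (S)-2-(4-allyl-2,6-dimethoxyphenoxy)-1-(3,4-dimethoxyphenyl)propan-1-one
Conditions: MeI (5 equiv), N-(2,3,4-trifluorobenzyl)-O-allyl-10,11-dihydrocinchonidinium bromide (10 mol %), CsOH·H2O (4 equiv), CH2Cl2/n-hexane 1:1, −40 °C, 24 h, cold aqueous NH4Cl quench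
Reagents that add atoms: iodomethane, CI
Why: Proposed new method: enantioselective phase-transfer C-methylation of an α-aryloxy aryl ketone, in which solid CsOH·H2O deprotonates the CH2 of 3 (flanked by C=O and OAr, pKa about 21) at the interface to the Z-enolate (aryloxy O cis to O−), which enters the organic phase as a tight ion pair with the cinchonidinium cation whose quinoline and trifluorobenzyl walls shield one face, so MeI attacks C8 by SN2 on the open face (the C8 Si face gives S); the methylated product is less acidic and hindered by allylic 1,3-strain towards re-enolisation at −40 °C, which limits racemisation and dimethylation, and the closest known reaction type is the cinchona-ammonium phase-transfer alkylation of glycine imine esters and of α-alkoxy (glycolate-type) aryl ketones with benzylic or allylic halides, which has not been shown for α-aryloxy ketones or for methylation at an O-aryl carbon.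

**Step 3**
Reactants: 4 (S)-2-(4-allyl-2,6-dimethoxyphenoxy)-1-(3,4-dimethoxyphenyl)propan-1-one
Product: 5 (1R,2S)-2-(4-allyl-2,6-dimethoxyphenoxy)-1-(3,4-dimethoxyphenyl)propan-1-ol
Conditions: Zn(BH4)2 (1.5 equiv, Et2O solution), Et2O/CH2Cl2, −30 → 0 °C; then H2O
Reagents that add atoms: none
Why: Chelation-controlled (Cram-chelate) ketone reduction, in which zinc bridges the carbonyl O and the aryloxy O (helped by an ortho-methoxy group), holding C=O and C8–O syn-periplanar so that hydride enters from the C8–H side, anti to CH3, giving the erythro (7R) carbinol; C8 is untouched under these non-basic conditions and the terminal alkene is not hydroborated at this temperature.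

**Step 4**
Reactants: 5 (1R,2S)-2-(4-allyl-2,6-dimethoxyphenoxy)-1-(3,4-dimethoxyphenyl)propan-1-ol
Product: 6 Maceneolignan H, (1R,2S)-2-(4-allyl-2,6-dimethoxyphenoxy)-1-(3,4-dimethoxyphenyl)propyl acetate
Conditions: Ac2O (2 equiv), pyridine (3 equiv), 4-(dimethylamino)pyridine (5 mol %), CH2Cl2, 0 °C → rt
Reagents that add atoms: acetic anhydride, CC(=O)OC(C)=O
Why: DMAP-catalysed O-acylation (nucleophilic acyl-transfer catalysis) of the secondary benzylic alcohol, in which the C7–O bond is never broken, so both stereocentres are retained.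

**Compound list**
1 | 2-bromo-1-(3,4-dimethoxyphenyl)ethan-1-one | COc1ccc(C(=O)CBr)cc1OC | starting material
2 | 4-allyl-2,6-dimethoxyphenol (methoxyeugenol) | C=CCc1cc(OC)c(O)c(OC)c1 | starting material
3 | 2-(4-allyl-2,6-dimethoxyphenoxy)-1-(3,4-dimethoxyphenyl)ethan-1-one | C=CCc1cc(OC)c(OCC(=O)c2ccc(OC)c(OC)c2)c(OC)c1 | intermediate
4 | (S)-2-(4-allyl-2,6-dimethoxyphenoxy)-1-(3,4-dimethoxyphenyl)propan-1-one | C=CCc1cc(OC)c(O[C@@H](C)C(=O)c2ccc(OC)c(OC)c2)c(OC)c1 | intermediate
5 | (1R,2S)-2-(4-allyl-2,6-dimethoxyphenoxy)-1-(3,4-dimethoxyphenyl)propan-1-ol | C=CCc1cc(OC)c(O[C@@H](C)[C@H](O)c2ccc(OC)c(OC)c2)c(OC)c1 | intermediate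
6 | Maceneolignan H, (1R,2S)-2-(4-allyl-2,6-dimethoxyphenoxy)-1-(3,4-dimethoxyphenyl)propyl acetate | C=CCc1cc(OC)c(O[C@@H](C)[C@H](OC(C)=O)c2ccc(OC)c(OC)c2)c(OC)c1 | target

**Step count and risks**
Total steps: 4. Longest linear sequence: 4 (from 1 or 2).

The three steps most likely to fail:

Step 2 (the proposed new methylation). The risks are moderate ee with the small electrophile, a facial sense opposite to the analogy (the cinchonine-derived pseudoenantiomeric salt would then be tried first), dimethylation, and base-induced racemisation of 4. The fallback sets C8 by known organocatalytic chemistry; it sets out from phenol 2 and comes back to the route at 4. Commercial 1-(3,4-dimethoxyphenyl)propan-1-one F1 is silylated (TBSOTf, Et3N, CH2Cl2, 0 °C) to (Z)-tert-butyl{[1-(3,4-dimethoxyphenyl)prop-1-en-1-yl]oxy}dimethylsilane F2. Shi epoxidation of F2 (1,2:4,5-di-O-isopropylidene-β-D-erythro-2,3-hexodiulo-2,6-pyranose 30 mol %, KHSO5, K2CO3 buffer pH 10.5, MeCN/CH2(OMe)2, 0 °C) gives the labile (2S,3R)-2-(tert-butyldimethylsilyloxy)-2-(3,4-dimethoxyphenyl)-3-methyloxirane F3 (not isolated). On mildly acidic work-up this collapses and is desilylated to (R)-2-hydroxy-1-(3,4-dimethoxyphenyl)propan-1-one F4. Mitsunobu coupling of F4 with phenol 2 (PPh3, DIAD, THF, 0 °C) inverts C8 and gives 4.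

Step 3 (diastereoselective reduction). The aryl ether oxygen is a weak donor, so chelation may be incomplete and the erythro:threo ratio modest; the minor threo isomer is separable by chromatography at the alcohol stage. The fallback reverses the strategy, making the threo alcohol on purpose and inverting C7 during ester formation; it sets out from 4 and comes back at 6, bypassing 5. Non-chelating Felkin–Anh reduction of 4 with KBH(s-Bu)3 (THF, −78 °C) gives (1S,2S)-2-(4-allyl-2,6-dimethoxyphenoxy)-1-(3,4-dimethoxyphenyl)propan-1-ol F5. Mitsunobu esterification of F5 with acetic acid (PPh3, DIAD, AcOH, toluene, 0 °C) inverts C7 and gives 6 directly.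

Step 1 (etherification). The di-ortho-substituted phenoxide is hindered, and bromoketone 1 can self-condense or decompose under base. The fallback builds ketone 3 by C–C instead of C–O bond formation to a bromoketone; it sets out from 2 and comes back at 3. Phenol 2 is O-alkylated with commercial 2-chloro-N-methoxy-N-methylacetamide (K2CO3, NaI cat., DMF, 60 °C) to give 2-(4-allyl-2,6-dimethoxyphenoxy)-N-methoxy-N-methylacetamide F6. Addition of commercial 3,4-dimethoxyphenylmagnesium bromide to this Weinreb amide (THF, 0 °C) gives 3.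

**Further compounds**
F1 | step 2 | 1-(3,4-dimethoxyphenyl)propan-1-one | CCC(=O)c1ccc(OC)c(OC)c1
F2 | step 2 | (Z)-tert-butyl{[1-(3,4-dimethoxyphenyl)prop-1-en-1-yl]oxy}dimethylsilane | C/C=C(\O[Si](C)(C)C(C)(C)C)c1ccc(OC)c(OC)c1
F3 | step 2 | (2S,3R)-2-(tert-butyldimethylsilyloxy)-2-(3,4-dimethoxyphenyl)-3-methyloxirane | C[C@H]1O[C@]1(O[Si](C)(C)C(C)(C)C)c1ccc(OC)c(OC)c1
F4 | step 2 | (R)-2-hydroxy-1-(3,4-dimethoxyphenyl)propan-1-one | C[C@@H](O)C(=O)c1ccc(OC)c(OC)c1
F5 | step 3 | (1S,2S)-2-(4-allyl-2,6-dimethoxyphenoxy)-1-(3,4-dimethoxyphenyl)propan-1-ol | C=CCc1cc(OC)c(O[C@@H](C)[C@@H](O)c2ccc(OC)c(OC)c2)c(OC)c1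
F6 | step 1 | 2-(4-allyl-2,6-dimethoxyphenoxy)-N-methoxy-N-methylacetamide | C=CCc1cc(OC)c(OCC(=O)N(C)OC)c(OC)c1
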